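**Retrosynthetic overview**

- The target is reached by BBr3 cleavage of three methyl ethers from a 2-aryloxy-4-alkylphenol, which comes from a cyclohexenone by loss of H2. Rings A, B and D are bought as arenes; ring C is the only ring built, and it is aromatised last.
- Feature: in ring C the hydroxyl carbon C2 has the diaryl ether oxygen on its neighbour C1 and the arylethyl chain para to it on C5. These three atoms are the carbonyl carbon, the α-carbon and the 4-position of a 6-aryloxy-4-alkylcyclohex-2-enone.
- Key disconnection: the enone is cut at C1–C6 (Michael addition) and C3–C4 (aldol condensation) into an aryloxyacetone carrying rings A and B and a 2-methylidene aldehyde carrying ring D. The ether oxygen is placed beforehand by SN2 displacement on chloroacetone, so no aryl–oxygen coupling is needed.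
- Fragments: the A–B bibenzyl phenol by Horner–Wadsworth–Emmons olefination and hydrogenation; the ring D enal by Wittig chain extension of 2,5-dimethoxybenzaldehyde, hydrogenation, acetal hydrolysis and α-methylenation.

Key step: step 8

Remark: the target has no stereocenter. The two stereocenters created in step 8 are removed in step 9, so racemic material and diastereomer mixtures are carried forward unseparated.

**Route**

Step 1
Reactants: 1 4-(benzyloxy)benzaldehyde; 2 diethyl (3-methoxybenzyl)phosphonate
Product: 4 1-(benzyloxy)-4-[(E)-2-(3-methoxyphenyl)ethenyl]benzene, via potassium phosphonate carbanion 3 (not isolated)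
Conditions: KOtBu, THF, 0 °C; then 1, 0 °C → rt
Reagents that add atoms: none
Why: Horner–Wadsworth–Emmons olefination of a non-enolisable aromatic aldehyde with a benzylic phosphonate carbanion should give the (E)-stilbene that joins rings A and B, with a water-soluble phosphate as by-product.

Step 2
Reactants: 4 1-(benzyloxy)-4-[(E)-2-(3-methoxyphenyl)ethenyl]benzene
Product: 6 4-[2-(3-methoxyphenyl)ethyl]phenol, via saturated benzyl ether 5 (not isolated)
Conditions: H2 (1 atm), 10% Pd/C, EtOAc–MeOH, rt
Reagents that add atoms: none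
Why: Catalytic hydrogenation over palladium on carbon should saturate the stilbene double bond and then hydrogenolyse the benzyl ether in the same flask, the aryl methyl ether being inert.

Step 3
Reactants: 6 4-[2-(3-methoxyphenyl)ethyl]phenol; 7 chloroacetone
Product: 8 1-{4-[2-(3-methoxyphenyl)ethyl]phenoxy}propan-2-one
Conditions: K2CO3, KI (cat.), acetone, reflux
Reagents that add atoms: none
Why: Williamson ether synthesis, in which the phenoxide displaces halide from the activated α-halo ketone in an SN2 reaction and so installs the future diaryl ether oxygen of ring C without an aryl–oxygen coupling.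

Step 4
Reactants: 9 2,5-dimethoxybenzaldehyde; 10 [2-(1,3-dioxolan-2-yl)ethyl]triphenylphosphonium bromide
Product: 12 2-[(Z)-3-(2,5-dimethoxyphenyl)prop-2-en-1-yl]-1,3-dioxolane (Z/E mixture; Z drawn), via phosphonium ylide 11 (not isolated)
Conditions: KOtBu, THF, 0 °C; then 9, 0 °C → rt
Reagents that add atoms: none
Why: Wittig olefination of an aromatic aldehyde with a non-stabilised ylide attaches the masked four-carbon aldehyde chain to ring D, and the alkene geometry is of no consequence because step 5 removes the double bond.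

Step 5
Reactants: 12 2-[(Z)-3-(2,5-dimethoxyphenyl)prop-2-en-1-yl]-1,3-dioxolane
Product: 13 2-[3-(2,5-dimethoxyphenyl)propyl]-1,3-dioxolane
Conditions: H2 (1 atm), 10% Pd/C, EtOAc, rt
Reagents that add atoms: none
Why: Heterogeneous hydrogenation of the styrenyl alkene under neutral conditions should leave the dioxolane and the methyl ethers untouched.

Step 6
Reactants: 13 2-[3-(2,5-dimethoxyphenyl)propyl]-1,3-dioxolane
Product: 14 4-(2,5-dimethoxyphenyl)butanal
Conditions: 1 M HCl, THF, rt
Reagents that add atoms: water, O
Why: Acid-catalysed acetal hydrolysis, in which dilute acid at room temperature should free the aldehyde without cyclising it onto the electron-rich ring D.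

Step 7
Reactants: 14 4-(2,5-dimethoxyphenyl)butanal
Product: 15 4-(2,5-dimethoxyphenyl)-2-methylidenebutanal
Conditions: 37% aq. CH2O, pyrrolidine (10 mol%), EtCO2H (10 mol%), iPrOH, 45 °C
Reagents that add atoms: formaldehyde, C=O
Why: Amine-catalysed Mannich condensation with elimination (α-methylenation of an aldehyde), in which the enamine of 14 adds to the formaldehyde-derived iminium ion and loss of the amine gives the 2-substituted acrolein.

Step 8
Reactants: 8 1-{4-[2-(3-methoxyphenyl)ethyl]phenoxy}propan-2-one; 15 4-(2,5-dimethoxyphenyl)-2-methylidenebutanal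
Product: 18 cis-4-[2-(2,5-dimethoxyphenyl)ethyl]-6-{4-[2-(3-methoxyphenyl)ethyl]phenoxy}cyclohex-2-en-1-one (racemic; 4S,6R enantiomer drawn), via keto aldehyde 16 (not isolated), via aldol 17 (not isolated)
Conditions: pyrrolidine (30 mol%), PhCO2H (30 mol%), toluene, rt, slow addition of 15; then 4 Å MS, 70 °C
Reagents that add atoms: none
Why: Proposed new method: pyrrolidine should convert ketone 8 into its enamine on the aryloxy-bearing side (the more acidic α-carbon, giving the more substituted, oxygen-stabilised enamine), and this carbon adds to the unsubstituted CH2 terminus of enal 15 to form the C1–C6 bond of ring C in keto aldehyde 16; the methyl group, again as its enamine, then attacks the aldehyde to form C3–C4 in aldol 17, and loss of water gives the conjugated enone. The closest known reaction types are the Stork enamine Michael addition of ketones to acroleins, the amine-catalysed reactions of alkoxyacetones at their oxygenated carbon, and the Robinson annulation of β-keto esters with enals. Ring C closes in a 6-(enolendo)-exo-trig aldol, the only closure open to 16 because every other enol–carbonyl pairing would give a four-membered ring. Of the two new stereocenters, the chain-bearing carbon is set without control in the protonation after the Michael addition and the aryloxy-bearing carbon stays epimerisable next to the carbonyl, so the diequatorial cis isomer should prevail at equilibrium, and neither center matters because step 9 removes both. The step needs cross-reaction of donor and acceptor, which is secured because 8 has no acceptor site and 15 has no α-hydrogen and an unhindered 1,1-disubstituted alkene terminus. Site selectivity between the two α-carbons of 8 is favoured by the aryloxy group but is not essential, because attack through the methyl group would lead by the same aldol closure to the 2-aryloxy-4-alkylcyclohex-2-enone, which step 9 would convert into the same phenol 20.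

Step 9
Reactants: 18 cis-4-[2-(2,5-dimethoxyphenyl)ethyl]-6-{4-[2-(3-methoxyphenyl)ethyl]phenoxy}cyclohex-2-en-1-one
Product: 20 4-[2-(2,5-dimethoxyphenyl)ethyl]-2-{4-[2-(3-methoxyphenyl)ethyl]phenoxy}phenol, via cyclohexadienone tautomer 19 (not isolated)
Conditions: Pd(O2CCF3)2 (5 mol%), 2-(dimethylamino)pyridine (10 mol%), TsOH·H2O (20 mol%), O2 (1 atm), DMSO, 80 °C
Reagents that add atoms: none
Why: Aerobic dehydrogenation of a cyclohexenone to a phenol by divalent palladium, in which a palladium enolate at the aryloxy-bearing α'-carbon undergoes β-hydride elimination toward the ring CH2 to give dienone 19, which tautomerises to the phenol while O2 reoxidises zerovalent palladium; the aryloxy group sits on the palladated carbon and cannot be lost by β-elimination, and both stereocenters disappear.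

Step 10
Reactants: 20 4-[2-(2,5-dimethoxyphenyl)ethyl]-2-{4-[2-(3-methoxyphenyl)ethyl]phenoxy}phenol
Product: 22 2-[2-(4-hydroxy-3-{4-[2-(3-hydroxyphenyl)ethyl]phenoxy}phenyl)ethyl]benzene-1,4-diol (CNP0300581.0), via tetrakis(dibromoboryl) ether 21 (not isolated)
Conditions: BBr3 (6 equiv), CH2Cl2, −78 °C → rt; then H2O, 0 °C, under argon
Reagents that add atoms: none
Why: Lewis acid cleavage of aryl methyl ethers, in which BBr3 coordinates each methoxy oxygen and bromide attacks the methyl carbon in an SN2 step, whereas the diaryl ether has no sp3 carbon to attack and survives; aqueous work-up hydrolyses boryl ether 21 to the four free phenols.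

**Compound list**

1 | 4-(benzyloxy)benzaldehyde | O=Cc1ccc(OCc2ccccc2)cc1 | starting material
2 | diethyl (3-methoxybenzyl)phosphonate | CCOP(=O)(Cc1cccc(OC)c1)OCC | starting material
3 | potassium salt of the carbanion of 2 | CCOP(=O)([CH-]c1cccc(OC)c1)OCC.[K+] | intermediate (not isolated)
4 | 1-(benzyloxy)-4-[(E)-2-(3-methoxyphenyl)ethenyl]benzene | COc1cccc(/C=C/c2ccc(OCc3ccccc3)cc2)c1 | intermediate
5 | 1-(benzyloxy)-4-[2-(3-methoxyphenyl)ethyl]benzene | COc1cccc(CCc2ccc(OCc3ccccc3)cc2)c1 | intermediate (not isolated)
6 | 4-[2-(3-methoxyphenyl)ethyl]phenol | COc1cccc(CCc2ccc(O)cc2)c1 | intermediate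
7 | chloroacetone | CC(=O)CCl | starting material
8 | 1-{4-[2-(3-methoxyphenyl)ethyl]phenoxy}propan-2-one | CC(=O)COc1ccc(CCc2cccc(OC)c2)cc1 | intermediate
9 | 2,5-dimethoxybenzaldehyde | COc1ccc(OC)c(C=O)c1 | starting material
10 | [2-(1,3-dioxolan-2-yl)ethyl]triphenylphosphonium bromide | [Br-].C1COC(CC[P+](c2ccccc2)(c2ccccc2)c2ccccc2)O1 | starting material
11 | [2-(1,3-dioxolan-2-yl)ethylidene]triphenylphosphorane | C1COC(CC=P(c2ccccc2)(c2ccccc2)c2ccccc2)O1 | intermediate (not isolated)
12 | 2-[(Z)-3-(2,5-dimethoxyphenyl)prop-2-en-1-yl]-1,3-dioxolane (Z/E mixture; Z drawn) | COc1ccc(OC)c(/C=C\CC2OCCO2)c1 | intermediate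
13 | 2-[3-(2,5-dimethoxyphenyl)propyl]-1,3-dioxolane | COc1ccc(OC)c(CCCC2OCCO2)c1 | intermediate
14 | 4-(2,5-dimethoxyphenyl)butanal | COc1ccc(OC)c(CCCC=O)c1 | intermediate
15 | 4-(2,5-dimethoxyphenyl)-2-methylidenebutanal | C=C(CCc1cc(OC)ccc1OC)C=O | intermediate
16 | 2-[2-(2,5-dimethoxyphenyl)ethyl]-4-{4-[2-(3-methoxyphenyl)ethyl]phenoxy}-5-oxohexanal (diastereomer mixture) | CC(=O)C(CC(C=O)CCc1cc(OC)ccc1OC)Oc1ccc(CCc2cccc(OC)c2)cc1 | intermediate (not isolated)
17 | 4-[2-(2,5-dimethoxyphenyl)ethyl]-5-hydroxy-2-{4-[2-(3-methoxyphenyl)ethyl]phenoxy}cyclohexan-1-one (diastereomer mixture) | O=C1CC(O)C(CCc2cc(OC)ccc2OC)CC1Oc1ccc(CCc2cccc(OC)c2)cc1 | intermediate (not isolated)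
18 | cis-4-[2-(2,5-dimethoxyphenyl)ethyl]-6-{4-[2-(3-methoxyphenyl)ethyl]phenoxy}cyclohex-2-en-1-one (racemic; 4S,6R enantiomer drawn) | O=C1C=C[C@@H](CCc2cc(OC)ccc2OC)C[C@H]1Oc1ccc(CCc2cccc(OC)c2)cc1 | intermediate
19 | 4-[2-(2,5-dimethoxyphenyl)ethyl]-2-{4-[2-(3-methoxyphenyl)ethyl]phenoxy}cyclohexa-2,5-dien-1-one (racemic) | O=C1C=CC(CCc2cc(OC)ccc2OC)C=C1Oc1ccc(CCc2cccc(OC)c2)cc1 | intermediate (not isolated)
20 | 4-[2-(2,5-dimethoxyphenyl)ethyl]-2-{4-[2-(3-methoxyphenyl)ethyl]phenoxy}phenol | COc1cccc(CCc2ccc(Oc3cc(CCc4cc(OC)ccc4OC)ccc3O)cc2)c1 | intermediate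
21 | tetrakis(O-dibromoboryl) derivative of 22 | BrB(Br)Oc1cccc(CCc2ccc(Oc3cc(CCc4cc(OB(Br)Br)ccc4OB(Br)Br)ccc3OB(Br)Br)cc2)c1 | intermediate (not isolated)
22 | 2-[2-(4-hydroxy-3-{4-[2-(3-hydroxyphenyl)ethyl]phenoxy}phenyl)ethyl]benzene-1,4-diol | Oc1cccc(CCc2ccc(Oc3cc(CCc4cc(O)ccc4O)ccc3O)cc2)c1 | target

**Step count**

Total: 10 steps. Longest linear sequence: 7 steps (steps 4 to 10, from 2,5-dimethoxybenzaldehyde 9). The other branch (steps 1 to 3) joins at step 8.

**Steps most likely to fail**

Step 8 (proposed new method). Enamine formation from the aryloxy ketone may be slow. The enal could then be lost to amine-promoted migration of its double bond into the chain and to oligomerisation before the Michael addition takes place, or the adduct may add a second molecule of enal. The fallback uses known chemistry, sets out from phenol 6 and enal 15 and returns at enone 18; it activates the donor carbon as a β-keto ester. Phenol 6 is O-alkylated with methyl 2-chloroacetoacetate (K2CO3, acetone, reflux) to give methyl 2-{4-[2-(3-methoxyphenyl)ethyl]phenoxy}-3-oxobutanoate F1. Base-catalysed Michael addition of F1 to 15 (DBU cat., THF, 0 °C) should give methyl 2-acetyl-6-(2,5-dimethoxyphenyl)-4-formyl-2-{4-[2-(3-methoxyphenyl)ethyl]phenoxy}hexanoate F2. Aldol condensation (TsOH cat., toluene, reflux, water separator), in which only the methyl group can enolise toward a six-membered ring, closes ring C to methyl 5-[2-(2,5-dimethoxyphenyl)ethyl]-1-{4-[2-(3-methoxyphenyl)ethyl]phenoxy}-2-oxocyclohex-3-ene-1-carboxylate F3. Krapcho demethoxycarbonylation (LiCl, wet DMSO, 150 °C) then gives 18.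

Step 9. The catalyst may aggregate to palladium metal before conversion is complete, and the electron-rich phenol may undergo oxidative coupling under O2. The fallback sets out from 18 and returns at 20. Kinetic deprotonation of 18 at the aryloxy-bearing α'-carbon (LiN(iPr)2, THF, −78 °C) and trapping with PhSeCl should give 4-[2-(2,5-dimethoxyphenyl)ethyl]-6-{4-[2-(3-methoxyphenyl)ethyl]phenoxy}-6-(phenylselanyl)cyclohex-2-en-1-one F4. Oxidation with H2O2 (CH2Cl2, pyridine, 0 °C) gives the corresponding selenoxide, 6-(benzeneseleninyl)-4-[2-(2,5-dimethoxyphenyl)ethyl]-6-{4-[2-(3-methoxyphenyl)ethyl]phenoxy}cyclohex-2-en-1-one F5. Its syn-elimination can only take a hydrogen from the ring CH2, which gives dienone 19 and, by tautomerisation, phenol 20.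

Step 7. Aldehyde 14 may undergo self-aldol condensation under the amine catalyst, and the enal may dimerise by hetero-Diels–Alder reaction or polymerise on concentration and storage. The fallback sets out from 14 and returns at 15; it introduces the methylene stoichiometrically and keeps the enal in masked, storable form. Aldehyde 14 and dimethyl(methylidene)ammonium iodide (CH2Cl2, rt, basic work-up) give the Mannich base 2-[(dimethylamino)methyl]-4-(2,5-dimethoxyphenyl)butanal F6. Quaternisation with MeI gives 4-(2,5-dimethoxyphenyl)-2-formyl-N,N,N-trimethylbutan-1-aminium iodide F7. Brief treatment of F7 with aqueous NaHCO3 and CH2Cl2 at 0 °C releases 15 by elimination immediately before step 8.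

**Further compounds**

F1 | step 8 | methyl 2-{4-[2-(3-methoxyphenyl)ethyl]phenoxy}-3-oxobutanoate (racemic) | COC(=O)C(Oc1ccc(CCc2cccc(OC)c2)cc1)C(C)=O
F2 | step 8 | methyl 2-acetyl-6-(2,5-dimethoxyphenyl)-4-formyl-2-{4-[2-(3-methoxyphenyl)ethyl]phenoxy}hexanoate (diastereomer mixture) | COC(=O)C(CC(C=O)CCc1cc(OC)ccc1OC)(Oc1ccc(CCc2cccc(OC)c2)cc1)C(C)=O
F3 | step 8 | methyl 5-[2-(2,5-dimethoxyphenyl)ethyl]-1-{4-[2-(3-methoxyphenyl)ethyl]phenoxy}-2-oxocyclohex-3-ene-1-carboxylate (diastereomer mixture) | COC(=O)C1(Oc2ccc(CCc3cccc(OC)c3)cc2)CC(CCc2cc(OC)ccc2OC)C=CC1=O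
F4 | step 9 | 4-[2-(2,5-dimethoxyphenyl)ethyl]-6-{4-[2-(3-methoxyphenyl)ethyl]phenoxy}-6-(phenylselanyl)cyclohex-2-en-1-one (diastereomer mixture) | O=C1C=CC(CCc2cc(OC)ccc2OC)CC1([Se]c1ccccc1)Oc1ccc(CCc2cccc(OC)c2)cc1
F5 | step 9 | 6-(benzeneseleninyl)-4-[2-(2,5-dimethoxyphenyl)ethyl]-6-{4-[2-(3-methoxyphenyl)ethyl]phenoxy}cyclohex-2-en-1-one (diastereomer mixture) | O=C1C=CC(CCc2cc(OC)ccc2OC)CC1([Se](=O)c1ccccc1)Oc1ccc(CCc2cccc(OC)c2)cc1
F6 | step 7 | 2-[(dimethylamino)methyl]-4-(2,5-dimethoxyphenyl)butanal (racemic) | CN(C)CC(CCc1cc(OC)ccc1OC)C=O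
F7 | step 7 | 4-(2,5-dimethoxyphenyl)-2-formyl-N,N,N-trimethylbutan-1-aminium iodide (racemic) | C[N+](C)(C)CC(CCc1cc(OC)ccc1OC)C=O.[I-]
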